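The vessel holds a charge of starting material under held gas, and the gas reaches it as dissolved coupling partner.

    coupling partner + single product → double product + released group (k1 = 1.2 × 10⁻⁴ /M/min)
    gas ⇌ coupling partner, rate k2*(csat - [coupling partner]) (k2 = 0.0078 /min, csat = 110 mM)
    coupling partner + double product ⇌ triple product + released group (K3 = 9.1, k3 = 0.0046 /M/min)
    starting material + coupling partner → single product + released group (k4 = 0.0072 /M/min)

all flasks: starting material 0.79 M; gas 110 mM (held)
- Saturday's: time 30 h
- Monday's: time 60 h

- which of these there is most of at the end, counted by the starting material in it, Saturday's (single product / double product / starting material / triple product)
- which of these there is most of at the end, counted by the starting material in it, Monday's (single product / double product / starting material / triple product)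
- the largest of these amounts at the end, in percent of the starting material charged, Saturday's
- the largest of these amounts at the end, in percent of the starting material charged, Monday's

**Partner balance.** The dissolved coupling partner stands lower than the starting material, with saturation at 110 mM against 0.79 M. I set its refill from the gas equal to its uptake by the first coupling, the usual steady-state assumption. Uptake and refill coefficients match when starting material stands at 1.08 M. The dissolved level is then saturation divided by one plus starting material over that amount, so Saturday's begins near 63.5 mM once filled.

**Crossing time.** Putting that level into the loss of starting material gives two added terms for using half the charge. One is 14.6 h for the coupling at saturation, and the other is 7.67 h for delivering the partner. Their sum, 22.3 h, is my crossing time, the hour at which single product draws level with starting material. I neglect the second coupling, whose constant is 60.0 times smaller.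

**Two readings.** Saturday's, read at 30 h, and the same flask read at 8.0 h have identical charges, but they lie on opposite sides of the crossing. So I expect single product ahead on Saturday's and starting material ahead at the early reading. Past the crossing I hold the partner at 80.6 mM, which leaves 38.2 % of starting material on Saturday's and 13.4 % on Monday's. I therefore commit to single product at 61.8 % and 86.6 %.

**The forecast.** It names single product on Saturday's at 59 % and single product on Monday's at 86 %, on the ground that “a few percent goes beyond the single product”. Its Saturday's figure is lower than mine.

**The result.** Saturday's ends with single product at 59.2 %, and Monday's with single product at 85.8 %. In Saturday's flask single product and starting material hold the same of the charge at 23.9 h, later than my crossing time of 22.3 h and earlier than Saturday's reading. The same flask read earlier, at 8.0 h, does not have the forecast's single product ahead, for starting material stands higher there, at 82.6 %.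

The numbers of this flask belong to no real substance; no experiment stands behind them.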